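The tetrahydrofuran ring (C1–C2–O–C9–C10; eunicellane numbering, defined below) is disconnected at C9–C10 and, in the same operation, the oxonane at C7–C8. The key step uses three features: C9 is an ether carbon next to C8, which is β to the C7 methylene carbon; C10 is one end of a former cyclohexene C10=C11 bond; and the C11 hydroxyl is cis to the C12 octanoate. A C2-O-vinyl ether adds to a C7 aldehyde, the C9 oxocarbenium ion so formed inside the nine-membered ring is trapped by C10=C11, and the octanoate delivers the C11 oxygen. The precursor is an oxepane-fused cyclohexenyl octanoate bearing a vinyloxy group and a 4-oxobutyl chain.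

Key step: step 15

Remark (numbering): C1, C10, C11, C12, C13, C14 form the cyclohexane; C2 and C9 are the O-bearing carbons of the tetrahydrofuran; C3–C8 are the other oxonane carbons (C3 quaternary, C7 carries the C19 methylene); C15 (with the C16 methyl) and C17 (OCH2) complete the oxepane; C18 is the methyl on C3 and C20 the methyl on C11. β is the face of the cyclohexane on which C2 lies, α the opposite face.

Remark (assumptions): 1 and 2 are taken as purchasable. The C7 carbinol centre, which step 16 destroys, is carried as a mixture and has no descriptor in the SMILES.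

Step 1
Reactants: 1 (R)-2-methylglycidol; 2 (3-bromopropoxy)(tert-butyl)diphenylsilane
Product: 4 (2S)-6-[(tert-butyldiphenylsilyl)oxy]-2-methylhexane-1,2-diol, via {3-[(tert-butyldiphenylsilyl)oxy]propyl}magnesium bromide 3 (not isolated)
Conditions: 2 (2.2 equiv), Mg, THF, rt; then CuI (10 mol %), 1, THF, −30 to 0 °C; aq. NH4Cl
Reagents that add atoms: none
Why: Copper-catalysed Grignard opening of the 2,2-disubstituted epoxide (SN2 at the CH2 terminus, one equivalent of 3 serving as base for the hydroxyl) joins C4 to C5 and leaves the tertiary stereocentre (future C3) untouched, the cold magnesium alkoxide being too unreactive for Payne rearrangement.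

Step 2
Reactants: 4 (2S)-6-[(tert-butyldiphenylsilyl)oxy]-2-methylhexane-1,2-diol
Product: 5 (2S)-6-[(tert-butyldiphenylsilyl)oxy]-2-methyl-1,2-bis[(trimethylsilyl)oxy]hexane
Conditions: TMSCl (2.5 equiv), imidazole, DMF, 0 °C to rt
Reagents that add atoms: chlorotrimethylsilane, C[Si](C)(C)Cl
Why: Exhaustive silyl ether formation protects the tertiary hydroxyl and turns the primary one into a group that step 3 oxidises directly.

Step 3
Reactants: 5 (2S)-6-[(tert-butyldiphenylsilyl)oxy]-2-methyl-1,2-bis[(trimethylsilyl)oxy]hexane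
Product: 6 (2S)-6-[(tert-butyldiphenylsilyl)oxy]-2-methyl-2-[(trimethylsilyl)oxy]hexanal
Conditions: (COCl)2, DMSO, CH2Cl2, −78 to −40 °C; Et3N, −78 to 0 °C
Reagents that add atoms: none
Why: Under Swern conditions the primary trimethylsilyl ether is cleaved and oxidised in the flask while the tertiary silyl ether survives, giving an α-silyloxy aldehyde that has no α-hydrogen and cannot epimerise.

Step 4
Reactants: 7 (R)-(−)-carvone; 6 (2S)-6-[(tert-butyldiphenylsilyl)oxy]-2-methyl-2-[(trimethylsilyl)oxy]hexanal
Product: 10 (5R,6R)-6-[(1S,2S)-6-{[tert-butyl(diphenyl)silyl]oxy}-1,2-dihydroxy-2-methylhexyl]-2-methyl-5-(prop-1-en-2-yl)cyclohex-2-en-1-one, via lithium dienolate of carvone 8 (not isolated), via O-trimethylsilyl aldol adduct 9 (not isolated)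
Conditions: LiN(iPr)2, THF, −78 °C; 6, −78 °C; aq. NH4Cl; then citric acid, MeOH, 0 °C
Reagents that add atoms: none
Why: Kinetic lithium aldol addition of the α′-dienolate, which reacts on the face anti to the isopropenyl group (C1 trans to C14) and, as a cyclic E-enolate, through a Zimmerman–Traxler chair to the anti adduct (C2), while C3 comes from 6, whose two α-alkyl groups differ too little to override enolate control; acidic methanol then removes the tertiary trimethylsilyl group.

Step 5
Reactants: 10 the aldol diol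
Product: 11 C2-O-methoxymethyl ether of 10 (secondary hydroxyl protected; tertiary C3 hydroxyl free)
Conditions: MOMCl, iPr2NEt, Bu4NI (cat.), CH2Cl2, 0 °C to rt
Reagents that add atoms: chloromethyl methyl ether, COCCl
Why: Acetal formation under weakly basic conditions avoids retro-aldol and touches only the secondary hydroxyl, and the methoxymethyl group is chosen because it neither migrates nor competes as a nucleophile under the basic ring closure of step 9.

Step 6
Reactants: 11 the methoxymethyl ether
Product: 12 C11–C12 β-epoxy ketone of 11 (epoxide trans to the isopropenyl group)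
Conditions: 30% H2O2, NaOH (cat.), MeOH, 0 °C
Reagents that add atoms: hydrogen peroxide, OO
Why: Weitz–Scheffer nucleophilic epoxidation of the enone, in which hydroperoxide adds axially to C12 anti to the C14 isopropenyl group as in carvone itself, setting C11 and C12 (both C–O bonds β).

Step 7
Reactants: 12 the epoxy ketone
Product: 14 transposed allylic alcohol (C10=C11 alkene; 12β-OH; 2-OMOM; 3-OH; isopropenyl on C14), via epoxy hydrazone 13 (not isolated)
Conditions: N2H4·H2O, AcOH (cat.), MeOH, 0 °C to rt
Reagents that add atoms: none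
Why: Wharton transposition, in which the epoxy hydrazone fragments with loss of N2, moves the alkene to C10=C11 and keeps the C12–O bond, so C12 retains its β-oxygen.

Step 8
Reactants: 14 the allylic alcohol
Product: 16 triol (17-OH primary; 12β-OH; 3-OH; 15R), via B-alkyl-9-borabicyclo[3.3.1]nonane 15 (not isolated)
Conditions: 9-BBN (4 equiv), THF, 0 °C to rt; then NaOH, 30% H2O2, 0 °C
Reagents that add atoms: hydrogen peroxide, OO
Why: Hydroboration–oxidation with the bulky borane selects the 1,1-disubstituted alkene over the trisubstituted one, and C15 should be set by allylic strain control, the borane attacking the conformer in which H14 eclipses C15=C17 on the face anti to the large C1 branch (15R).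

Step 9
Reactants: 16 the triol
Product: 18 oxepane (C3–O–C17 closed; 12β-OH; 2-OMOM; 7-OTBDPS), via primary tosylate 17 (not isolated)
Conditions: TsCl (1.1 equiv), Et3N, Me3N·HCl (cat.), CH2Cl2, 0 °C; then NaH, THF (0.01 M), 0 to 45 °C
Reagents that add atoms: none
Why: Selective tosylation of the primary hydroxyl followed by intramolecular Williamson etherification (7-exo-tet) by the tertiary C3 alkoxide closes the oxepane without touching a stereocentre, because the O2 acetal is inert to base and the C12 alkoxide is trans to the C15 branch and cannot reach C17.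

Step 10
Reactants: 18 the oxepane alcohol
Product: 19 12α-octanoate (2-OMOM; 7-OTBDPS)
Conditions: octanoic acid, PPh3, DIAD, toluene, 0 °C to rt
Reagents that add atoms: octanoic acid, CCCCCCCC(=O)O
Why: Mitsunobu esterification inverts C12 by SN2 displacement and installs the ester of the target in one operation, placing it α and therefore cis to the oxygen that C11 receives in step 15.

Step 11
Reactants: 19 the octanoate
Product: 20 C2 alcohol (2-OH free; 7-OTBDPS)
Conditions: ZnBr2, n-PrSH, CH2Cl2, 0 °C
Reagents that add atoms: none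
Why: Lewis acid–thiol cleavage of the methoxymethyl acetal frees the C2 hydroxyl and leaves the silyl ether, the allylic ester and the alkene untouched.

Step 12
Reactants: 20 the C2 alcohol
Product: 21 C2-O-vinyl ether (7-OTBDPS)
Conditions: [Ir(cod)Cl]2 (2 mol %), Na2CO3, vinyl acetate, toluene, 100 °C
Reagents that add atoms: vinyl acetate, CC(=O)OC=C
Why: Iridium-catalysed transfer vinylation converts the hindered secondary alcohol into its vinyl ether (future C9 and C8) under weakly basic conditions that spare the ester and generate no cation next to the C10=C11 bond.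

Step 13
Reactants: 21 the vinyl ether
Product: 22 primary alcohol (7-OH; C2-O-vinyl)
Conditions: Bu4NF, AcOH (1:1), THF, 0 °C to rt
Reagents that add atoms: none
Why: Fluoride-mediated desilylation, buffered to protect the ester, frees the C7 hydroxyl, and the vinyl ether is stable to these conditions.

Step 14
Reactants: 22 the primary alcohol
Product: 23 vinyl ether aldehyde (C7 aldehyde; C2-O-vinyl; 12α-octanoate; C10=C11)
Conditions: Dess–Martin periodinane, pyridine, CH2Cl2, 0 °C to rt
Reagents that add atoms: none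
Why: Buffered Dess–Martin oxidation gives the aldehyde without the acid that would hydrolyse the vinyl ether.

Step 15
Reactants: 23 the vinyl ether aldehyde
Product: 27 tetracyclic diol ester (7-OH as epimer mixture; 11α-OH; 12α-octanoate), via BF3-bound oxonane oxocarbenium zwitterion 24 (not isolated), via dioxolanylium ion 25 (not isolated), via O11-octanoate isomer 26 (not isolated)
Conditions: BF3·OEt2 (2.2 equiv), 2,6-di-tert-butyl-4-methylpyridine, CH2Cl2 (0.001 M, slow addition of 23), −78 to −40 °C; aq. NaHCO3, 0 °C; then Et3N, CH2Cl2, rt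
Reagents that add atoms: water, O
Why: Proposed new method: BF3 activates the C7 aldehyde, the vinyl ether attacks it through C8 (Mukaiyama-type aldol that closes the oxonane, endo for the enol ether and exo for the carbonyl) and thereby creates the C9 oxocarbenium ion 24 inside the nine-membered ring; C10=C11 then adds to C9 (Prins cyclization, 5-exo for the alkene) to close the tetrahydrofuran, the C11 cation is captured by the carbonyl oxygen of the C12 octanoate to give 25, and water opens 25 to the cis hydroxy ester, any O11 ester 26 moving to O12 by 1,2-acyl shift. The closest known chemistry is the intermolecular Mukaiyama aldol–Prins cascade of alkyl enol ethers with aldehydes, together with Prins closures of oxocarbenium ions onto trisubstituted alkenes that end by ester participation; what is new is that the aldol event is intramolecular and forms a medium ring. C9 is fixed by C2 because C8 and C3 are tied together by the oxonane and must be cis on the new ring, C10 is fixed by C1 because the two-atom link C2–O allows only cis fusion to the cyclohexane, C11 follows from anti (trans-diaxial) addition with internal oxygen delivery from the α-oriented ester, and C7 forms as a mixture that step 16 removes. The step needs chemoselectivity (the enol ether and not C10=C11 must attack the aldehyde, secured by its far higher nucleophilicity), intramolecular reaction (secured by high dilution and the cis placement of the two chains on C2 and C3) and the right order of ring closure, which is inherent because the C9 cation does not exist before the oxonane is closed. The hindered pyridine removes stray acid that would protonate the vinyl ether and start a simple Prins reaction.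

Step 16
Reactants: 27 the tetracyclic diol ester
Product: 28 C7 ketone (11α-OH; 12α-octanoate)
Conditions: Dess–Martin periodinane, NaHCO3, CH2Cl2, rt
Reagents that add atoms: none
Why: Dess–Martin oxidation acts only on the secondary C7 alcohol, since the tertiary C11 alcohol cannot be oxidised, and both C7 epimers converge on one ketone.

Step 17
Reactants: 28 the C7 ketone
Product: 29 CNP0286133.1
Conditions: Zn, CH2Br2, TiCl4, THF, 0 °C; then 28, CH2Cl2, 0 °C to rt
Reagents that add atoms: dibromomethane, BrCBr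
Why: Takai–Lombardo methylenation with the non-basic zinc–titanium methylene reagent converts the ketone into the C7=C19 alkene without β-elimination of the C9 ether, acyl migration or attack on the ester or the free tertiary alcohol.

Compound list
1 | (R)-2-methylglycidol, (2R)-(2-methyloxiran-2-yl)methanol | OC[C@]1(C)CO1 | starting material
2 | (3-bromopropoxy)(tert-butyl)diphenylsilane | CC(C)(C)[Si](c1ccccc1)(c1ccccc1)OCCCBr | starting material
3 | {3-[(tert-butyldiphenylsilyl)oxy]propyl}magnesium bromide | CC(C)(C)[Si](c1ccccc1)(c1ccccc1)OCCC[Mg]Br | intermediate (not isolated)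
4 | (2S)-6-[(tert-butyldiphenylsilyl)oxy]-2-methylhexane-1,2-diol | CC(C)(C)[Si](c1ccccc1)(c1ccccc1)OCCCC[C@](C)(O)CO | intermediate
5 | (2S)-6-[(tert-butyldiphenylsilyl)oxy]-2-methyl-1,2-bis[(trimethylsilyl)oxy]hexane | CC(C)(C)[Si](c1ccccc1)(c1ccccc1)OCCCC[C@](C)(O[Si](C)(C)C)CO[Si](C)(C)C | intermediate
6 | (2S)-6-[(tert-butyldiphenylsilyl)oxy]-2-methyl-2-[(trimethylsilyl)oxy]hexanal | CC(C)(C)[Si](c1ccccc1)(c1ccccc1)OCCCC[C@](C)(O[Si](C)(C)C)C=O | intermediate
7 | (R)-(−)-carvone | CC1=CC[C@H](CC1=O)C(C)=C | starting material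
8 | lithium α′-dienolate of (R)-carvone | [Li]OC1=C[C@H](C(C)=C)CC=C1C | intermediate (not isolated)
9 | aldol adduct with the C3 hydroxyl still as trimethylsilyl ether | CC(C)(C)[Si](c1ccccc1)(c1ccccc1)OCCCC[C@](C)(O[Si](C)(C)C)[C@@H](O)[C@@H]2C(=O)C(C)=CC[C@H]2C(C)=C | intermediate (not isolated)
10 | (5R,6R)-6-[(1S,2S)-6-{[tert-butyl(diphenyl)silyl]oxy}-1,2-dihydroxy-2-methylhexyl]-2-methyl-5-(prop-1-en-2-yl)cyclohex-2-en-1-one | CC(C)(C)[Si](c1ccccc1)(c1ccccc1)OCCCC[C@](C)(O)[C@@H](O)[C@@H]2C(=O)C(C)=CC[C@H]2C(C)=C | intermediate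
11 | C2-O-methoxymethyl ether of 10 | CC(C)(C)[Si](c1ccccc1)(c1ccccc1)OCCCC[C@](C)(O)[C@@H](OCOC)[C@@H]2C(=O)C(C)=CC[C@H]2C(C)=C | intermediate
12 | C11–C12 β-epoxy ketone of 11 | CC(C)(C)[Si](c1ccccc1)(c1ccccc1)OCCCC[C@](C)(O)[C@@H](OCOC)[C@@H]2C(=O)[C@]3(C)O[C@@H]3C[C@H]2C(C)=C | intermediate
13 | hydrazone of 12 | CC(C)(C)[Si](c1ccccc1)(c1ccccc1)OCCCC[C@](C)(O)[C@@H](OCOC)[C@@H]2C(=NN)[C@]3(C)O[C@@H]3C[C@H]2C(C)=C | intermediate (not isolated)
14 | transposed allylic alcohol (C10=C11; 12β-OH; 2-OMOM; 3-OH; isopropenyl on C14) | CC(C)(C)[Si](c1ccccc1)(c1ccccc1)OCCCC[C@](C)(O)[C@@H](OCOC)[C@@H]2C=C(C)[C@H](O)C[C@H]2C(C)=C | intermediate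
15 | C17 B-alkyl-9-borabicyclo[3.3.1]nonane from 14 | CC(C)(C)[Si](c1ccccc1)(c1ccccc1)OCCCC[C@](C)(O)[C@@H](OCOC)[C@@H]2C=C(C)[C@H](O)C[C@H]2[C@@H](C)CB3C4CCCC3CCC4 | intermediate (not isolated)
16 | triol (17-OH; 12β-OH; 3-OH; 15R) | CC(C)(C)[Si](c1ccccc1)(c1ccccc1)OCCCC[C@](C)(O)[C@@H](OCOC)[C@@H]2C=C(C)[C@H](O)C[C@H]2[C@@H](C)CO | intermediate
17 | C17 tosylate of 16 | CC(C)(C)[Si](c1ccccc1)(c1ccccc1)OCCCC[C@](C)(O)[C@@H](OCOC)[C@@H]2C=C(C)[C@H](O)C[C@H]2[C@@H](C)COS(=O)(=O)c3ccc(C)cc3 | intermediate (not isolated)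
18 | oxepane-fused cyclohexenol (C3–O–C17 ether; 12β-OH; 2-OMOM; 7-OTBDPS) | CC(C)(C)[Si](c1ccccc1)(c1ccccc1)OCCCC[C@]2(C)OC[C@H](C)[C@@H]3C[C@@H](O)C(C)=C[C@H]3[C@@H]2OCOC | intermediate
19 | 12α-octanoate of the oxepane (2-OMOM; 7-OTBDPS) | CC(C)(C)[Si](c1ccccc1)(c1ccccc1)OCCCC[C@]2(C)OC[C@H](C)[C@@H]3C[C@H](OC(=O)CCCCCCC)C(C)=C[C@H]3[C@@H]2OCOC | intermediate
20 | C2 alcohol (2-OH; 12α-octanoate; 7-OTBDPS) | CC(C)(C)[Si](c1ccccc1)(c1ccccc1)OCCCC[C@]2(C)OC[C@H](C)[C@@H]3C[C@H](OC(=O)CCCCCCC)C(C)=C[C@H]3[C@@H]2O | intermediate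
21 | C2-O-vinyl ether (7-OTBDPS) | CC(C)(C)[Si](c1ccccc1)(c1ccccc1)OCCCC[C@]2(C)OC[C@H](C)[C@@H]3C[C@H](OC(=O)CCCCCCC)C(C)=C[C@H]3[C@@H]2OC=C | intermediate
22 | C7 primary alcohol with C2-O-vinyl ether | OCCCC[C@]1(C)OC[C@H](C)[C@@H]2C[C@H](OC(=O)CCCCCCC)C(C)=C[C@H]2[C@@H]1OC=C | intermediate
23 | C7 aldehyde with C2-O-vinyl ether (precursor of the key step) | O=CCCC[C@]1(C)OC[C@H](C)[C@@H]2C[C@H](OC(=O)CCCCCCC)C(C)=C[C@H]2[C@@H]1OC=C | intermediate
24 | nine-membered ring C9 oxocarbenium ion with BF3-bound C7 alkoxide (zwitterion) | F[B-](F)(F)OC1CCC[C@]2(C)OC[C@H](C)[C@@H]3C[C@H](OC(=O)CCCCCCC)C(C)=C[C@H]3[C@@H]2[O+]=CC1 | intermediate (not isolated)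
25 | tetracyclic 2-heptyl-1,3-dioxolan-2-ylium ion across O11 and O12 (C7 alkoxide BF3-bound) | F[B-](F)(F)OC1CCC[C@]2(C)OC[C@H](C)[C@@H]3C[C@@H]5O[C+](CCCCCCC)O[C@]5(C)[C@@H]4[C@H]3[C@@H]2O[C@H]4C1 | intermediate (not isolated)
26 | O11-octanoate isomer (12α-OH; 7-OH) | OC1CCC[C@]2(C)OC[C@H](C)[C@@H]3C[C@H](O)[C@](C)(OC(=O)CCCCCCC)[C@@H]4[C@H]3[C@@H]2O[C@H]4C1 | intermediate (not isolated)
27 | tetracyclic diol ester (7-OH epimer mixture; 11α-OH; 12α-octanoate) | OC1CCC[C@]2(C)OC[C@H](C)[C@@H]3C[C@H](OC(=O)CCCCCCC)[C@](C)(O)[C@@H]4[C@H]3[C@@H]2O[C@H]4C1 | intermediate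
28 | C7 ketone | O=C1CCC[C@]2(C)OC[C@H](C)[C@@H]3C[C@H](OC(=O)CCCCCCC)[C@](C)(O)[C@@H]4[C@H]3[C@@H]2O[C@H]4C1 | intermediate
29 | CNP0286133.1, (1S,2S,3S,9S,10R,11R,12S,14S,15R) in the numbering used here | C=C1CCC[C@]2(C)OC[C@H](C)[C@@H]3C[C@H](OC(=O)CCCCCCC)[C@](C)(O)[C@@H]4[C@H]3[C@@H]2O[C@H]4C1 | target

Total step count: 17. Longest linear sequence: 17 steps (1 or 2 to 29; carvone 7 enters at step 4).

Steps most likely to fail

Step 15 (the proposed new method). What may go wrong: intermolecular aldol oligomerisation, or protonation of the vinyl ether followed by a simple Prins closure, may outrun the nine-membered ring closure. The fallback uses known chemistry and separates ring closure from cation formation. Setting out from 23, vinylmagnesium bromide (THF, −78 °C) adds to the aldehyde to give the C7 vinyl carbinol F1. Enol ether–olefin ring-closing metathesis (second-generation Grubbs catalyst, toluene, 80 °C, high dilution) then gives the nine-membered cyclic enol ether F2 with loss of ethene. Camphorsulfonic acid (CH2Cl2, −40 °C) protonates C8 to give the ring oxocarbenium ion F3, which undergoes the same Prins closure to the dioxolanylium ion F4. Work-up with aqueous NaHCO3 and Et3N as in step 15 passes through 26 and returns to the route at 27.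

Step 8. What may go wrong: facial selectivity at C15 may be poor, because allylic strain control is weak for a 1,1-disubstituted alkene. The fallback replaces substrate control by catalyst control. Setting out from 14, copper hydride-catalysed hydroboration with pinacolborane (Cu(OAc)2, the enantiomer of DTBM-SEGPHOS that is matched to 15R, THF, rt) gives the pinacol boronate F5. Oxidation with NaBO3 returns to the route at 16.

Step 4. What may go wrong: selectivity at C2 may be low, because enolate control and the stereocentre of 6 are mismatched. The fallback makes C2 first and C3 afterwards from C2.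
- 2-Methylprop-2-en-1-ol is converted to its dianion F6 (n-BuLi, TMEDA) and alkylated with 2 to give the allylic alcohol F7, and MnO2 gives the achiral enal F8.
- Setting out from 7, enolate 8 adds to F8 to give the anti aldol adduct F9, with no stereocentre in the aldehyde to interfere.
- Epoxidation directed by the C2 hydroxyl (VO(acac)2, t-BuOOH) gives the erythro epoxy alcohol F10 and sets C3.
- MOMCl and iPr2NEt give the ether F11, and H2O2/NaOH gives the epoxy ketone F12.
- Hydrazine converts F12 through its hydrazone F13 into the allylic alcohol F14.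
- LiEt3BH opens the side-chain epoxide at its CH2 terminus, which becomes the C18 methyl, and frees the tertiary C3 hydroxyl, returning to the route at 14.

Further compounds
F1 | step 15 | C7 vinyl carbinol of 23 (C7 epimer mixture) | C=CC(O)CCC[C@]1(C)OC[C@H](C)[C@@H]2C[C@H](OC(=O)CCCCCCC)C(C)=C[C@H]2[C@@H]1OC=C
F2 | step 15 | nine-membered cyclic (Z)-enol ether (C8=C9; 7-OH) | OC1CCC[C@]2(C)OC[C@H](C)[C@@H]3C[C@H](OC(=O)CCCCCCC)C(C)=C[C@H]3[C@@H]2O/C=C\1
F3 | step 15 | ring C9 oxocarbenium ion with free 7-OH | OC1CCC[C@]2(C)OC[C@H](C)[C@@H]3C[C@H](OC(=O)CCCCCCC)C(C)=C[C@H]3[C@@H]2[O+]=CC1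
F4 | step 15 | tetracyclic dioxolanylium ion with free 7-OH | OC1CCC[C@]2(C)OC[C@H](C)[C@@H]3C[C@@H]5O[C+](CCCCCCC)O[C@]5(C)[C@@H]4[C@H]3[C@@H]2O[C@H]4C1
F5 | step 8 | C17 pinacol boronate from 14 | CC(C)(C)[Si](c1ccccc1)(c1ccccc1)OCCCC[C@](C)(O)[C@@H](OCOC)[C@@H]2C=C(C)[C@H](O)C[C@H]2[C@@H](C)CB3OC(C)(C)C(C)(C)O3
F6 | step 4 | dilithio dianion of 2-methylprop-2-en-1-ol | [Li]CC(=C)CO[Li]
F7 | step 4 | 6-[(tert-butyldiphenylsilyl)oxy]-2-methylidenehexan-1-ol | C=C(CO)CCCCO[Si](c1ccccc1)(c1ccccc1)C(C)(C)C
F8 | step 4 | 6-[(tert-butyldiphenylsilyl)oxy]-2-methylidenehexanal | C=C(C=O)CCCCO[Si](c1ccccc1)(c1ccccc1)C(C)(C)C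
F9 | step 4 | anti aldol adduct of carvone and F8 | CC(C)(C)[Si](c1ccccc1)(c1ccccc1)OCCCCC(=C)[C@@H](O)[C@@H]2C(=O)C(C)=CC[C@H]2C(C)=C
F10 | step 4 | erythro C3–C18 epoxy alcohol | CC(C)(C)[Si](c1ccccc1)(c1ccccc1)OCCCC[C@@]2(CO2)[C@@H](O)[C@@H]3C(=O)C(C)=CC[C@H]3C(C)=C
F11 | step 4 | C2-O-methoxymethyl ether of F10 | CC(C)(C)[Si](c1ccccc1)(c1ccccc1)OCCCC[C@@]2(CO2)[C@@H](OCOC)[C@@H]3C(=O)C(C)=CC[C@H]3C(C)=C
F12 | step 4 | C11–C12 β-epoxy ketone of F11 | CC(C)(C)[Si](c1ccccc1)(c1ccccc1)OCCCC[C@@]2(CO2)[C@@H](OCOC)[C@@H]3C(=O)[C@]4(C)O[C@@H]4C[C@H]3C(C)=C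
F13 | step 4 | hydrazone of F12 | CC(C)(C)[Si](c1ccccc1)(c1ccccc1)OCCCC[C@@]2(CO2)[C@@H](OCOC)[C@@H]3C(=NN)[C@]4(C)O[C@@H]4C[C@H]3C(C)=C
F14 | step 4 | transposed allylic alcohol with side-chain epoxide | CC(C)(C)[Si](c1ccccc1)(c1ccccc1)OCCCC[C@@]2(CO2)[C@@H](OCOC)[C@@H]3C=C(C)[C@H](O)C[C@H]3C(C)=C
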